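**Plan**

- Retrosynthetic cuts: the C9 acetate; C3=C4 (ring-closing metathesis of the ten-membered ring); C6–Cl (from C6–OH with inversion); C5–C6 (dienyl addition to a C6 lactol) together with the O7–C19 lactone bond; the C13–C14 epoxide and C11/C12 diol back to a ring A 1,3-diene; then C12–C13 and C1–C10 together.
- Enabling feature: the oxygen pattern of ring A (C11–C14) is that of a cyclohexa-1,3-diene C11=C12–C13=C14. This diene is the 6π-closure product of the triene C1=C14–C13=C12–C11=C10, whose central alkene is a Wittig bond; a butenolide ring delivers C2 (as a C–H-free carboxyl) cis to C13.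
- Forward order: L-arabinose gives an allylic phosphonium salt in which a furanose ring temporarily ties C6 (masked aldehyde) to O9. One-pot Wittig/6π with 5-hydroxy-3-methylbutenolide builds ring A. Then C2 carboxyl to vinyl carbinol, ring A oxygenation, furanose unmasking, C6 dienylation, γ-lactone, chloride, ten-membered ring, last acetate.
- Stereochemistry: C7 and C9 from L-arabinose; C8 by convex-face aldol; C10/C1 by disrotation whose sense is relayed from C9 through A(1,3) strain; C11/C12 and C13/C14 by substrate-directed oxidations; C2 by Felkin–Anh addition; C6 by chelation then inversion; C17 by thermodynamic equilibration.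

Key step: step 12

Remark: atoms carry briarane numbers (C1 quaternary with Me-15; C2–C9 chain of the ten-membered ring; ring A = C1, C10–C14 with Me-20 on C11; lactone C7–C8–C17(Me-18)–C19; C16 = exocyclic methylene on C5).

Remark: the aldol of step 4 is not expected to control C17, so compounds 7–9, 11–14, 18–23, 25–29, 32 and 33 are carried as C17 epimer pairs (that centre is left open in their SMILES) until the equilibration of step 21.

**Route**

Step 1
Reactants: 1 L-arabinose
Product: 2 5-O-(tert-butyldiphenylsilyl)-L-arabinofuranose (both anomers)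
Conditions: t-BuPh2SiCl, imidazole, DMF, 0 °C to rt
Reagents that add atoms: tert-butyl(chloro)diphenylsilane CC(C)(C)[Si](Cl)(c1ccccc1)c1ccccc1
Why: Selective silyl ether formation at the only primary hydroxyl, which exists only in the furanose and open forms, traps the sugar as the furanose; no stereocentre is made.

Step 2
Reactants: 2 5-O-(tert-butyldiphenylsilyl)-L-arabinofuranose
Product: 3 5-O-(tert-butyldiphenylsilyl)-1,2-O-isopropylidene-β-L-arabinofuranose
Conditions: 2,2-dimethoxypropane, TsOH·H2O (cat.), acetone, rt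
Reagents that add atoms: 2,2-dimethoxypropane COC(C)(C)OC
Why: Acid-catalysed transacetalisation closes the cis-fused dioxolane, which only the 1,2-cis (β) anomer can form, and leaves the hydroxyl on the future C8 free.

Step 3
Reactants: 3 5-O-(tert-butyldiphenylsilyl)-1,2-O-isopropylidene-β-L-arabinofuranose
Product: 4 5-O-(tert-butyldiphenylsilyl)-1,2-O-isopropylidene-β-L-threo-pentofuranos-3-ulose
Conditions: Dess–Martin periodinane, NaHCO3, CH2Cl2, rt
Reagents that add atoms: none
Why: Dess–Martin oxidation of the single secondary alcohol gives the C8 ketone flanked by C7 and C9, which already have the target configuration.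

Step 4
Reactants: 4 the 3-ulose; 5 tert-butyl propanoate
Product: 7 3-C-[1-(tert-butoxycarbonyl)ethyl]-5-O-(tert-butyldiphenylsilyl)-1,2-O-isopropylidene-β-L-lyxofuranose (C17 epimers), via lithium enolate 6 (not isolated)
Conditions: LiN(i-Pr)2, THF, −78 °C; then 4, −78 °C; aqueous NH4Cl at −78 °C
Reagents that add atoms: none
Why: Aldol addition of the ester enolate to the ketone from the convex face, anti to both the dioxolane and the C10 arm, sets C8 with its hydroxyl cis to O7; C17 is left uncontrolled.

Step 5
Reactants: 7 the silylated aldol adduct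
Product: 8 3-C-[1-(tert-butoxycarbonyl)ethyl]-1,2-O-isopropylidene-β-L-lyxofuranose (C17 epimers)
Conditions: Bu4NF, AcOH, THF, 0 °C to rt
Reagents that add atoms: none
Why: Fluoride desilylation of the primary silyl ether, buffered with acetic acid so that the tertiary aldol is not exposed to alkoxide and retro-aldol cleavage is avoided.

Step 6
Reactants: 8 the primary alcohol
Product: 9 3-C-[1-(tert-butoxycarbonyl)ethyl]-1,2-O-isopropylidene-β-L-lyxo-pentodialdo-1,4-furanose (C10 aldehyde; C17 epimers)
Conditions: Dess–Martin periodinane, NaHCO3, CH2Cl2, 0 °C to rt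
Reagents that add atoms: none
Why: Dess–Martin oxidation of the primary alcohol under buffered neutral conditions; the tertiary hydroxyl is inert and C9 should not epimerise.

Step 7
Reactants: 9 the C10 aldehyde; 10 2-(triphenylphosphoranylidene)propanal
Product: 11 (E)-enal in which C9 of the furanose carries CH=C(CH3)–CHO (C10=C11–C12; C17 epimers)
Conditions: toluene, 80 °C
Reagents that add atoms: none
Why: Wittig olefination with the stabilised ylide gives the E enal (C9 trans to C12), the geometry that later places C9 outward on the triene terminus.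

Step 8
Reactants: 11 the (E)-enal
Product: 12 (E)-allylic alcohol (C12–OH; C17 epimers)
Conditions: NaBH4, CeCl3·7H2O, MeOH, −20 °C
Reagents that add atoms: none
Why: Luche 1,2-reduction of the enal leaves the ester, acetal and alkene geometry untouched.

Step 9
Reactants: 12 the allylic alcohol
Product: 13 (E)-allylic bromide (C12–Br; C17 epimers)
Conditions: CBr4, PPh3, CH2Cl2, 0 °C
Reagents that add atoms: tetrabromomethane BrC(Br)(Br)Br
Why: Appel bromination of the primary allylic alcohol by SN2; the hindered tertiary hydroxyl does not react, and the E alkene prevents it from cyclising onto C12.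

Step 10
Reactants: 13 the allylic bromide
Product: 14 (E)-allylic triphenylphosphonium bromide (C17 epimers)
Conditions: PPh3, MeCN, 45 °C
Reagents that add atoms: triphenylphosphine c1ccc(cc1)P(c1ccccc1)c1ccccc1
Why: SN2 quaternisation of triphenylphosphine by the primary allylic bromide.

Step 11
Reactants: 15 3-methylfuran-2-carboxylic acid
Product: 16 5-hydroxy-3-methylfuran-2(5H)-one
Conditions: O2, visible light, 5,10,15,20-tetraphenylporphyrin (cat.), CH2Cl2, 0 °C
Reagents that add atoms: dioxygen O=O
Why: Singlet-oxygen [4+2] cycloaddition to the furan and decarboxylative fragmentation of the endoperoxide give the γ-hydroxybutenolide, a ring-locked form of (Z)-3-formyl-2-methylacrylic acid.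

Step 12
Reactants: 14 the allylic phosphonium bromide; 16 5-hydroxy-3-methylfuran-2(5H)-one
Product: 20 ring A diene acid (1,5-dimethylcyclohexa-2,4-diene-1-carboxylic acid carrying the branched furanose on the ring carbon C10; carboxyl cis to H-10; C17 epimers), via ring-opened potassium carboxylate 17 (not isolated), via phosphonium ylide 18 (not isolated), via triene acid 19 (not isolated)
Conditions: 16, KOt-Bu (1.0 equiv), THF/DMF, 0 °C; 14, KN(SiMe3)2 (1.0 equiv), THF, −78 °C; combine, −78 to 0 °C; AcOH; then toluene, 90 °C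
Reagents that add atoms: none
Why: Deprotonation of 14 gives a semistabilised allylic ylide whose salt-free Wittig reaction with the ring-opened butenolide 17 forms C12=C13, expected mainly Z, and the resulting (2Z,4Z,6E)-triene 19 then closes C1–C10 by thermal disrotatory 6π-electrocyclisation. The closest known reaction types are the couplings of allylic phosphonium ylides with γ-hydroxybutenolides used for 13-cis retinoids and the thermal hexatriene-to-cyclohexadiene closure of previtamin D type, here run in one pot as a formal [3+3] annulation. Ring A is closed in the pericyclic 6π disrotatory mode, with no ionic ring closure involved. C1 and C10 are set together: disrotation turns the outward groups (Me-15 and C9) cis and the inward groups (C2 carboxyl and H-10) cis, and the absolute sense is relayed from C9, whose hydrogen eclipses C10=C11 to avoid A(1,3) strain with Me-20, so that C1 should bond to C10 anti to the quaternary C8. The step needs Z geometry at C12=C13 (the 12E triene cannot close and can be returned by photochemical E/Z equilibration) and Z geometry at C1=C14, which is inherited from the butenolide ring. The inward substituent on C1 is a carboxyl without C–H, so the competing [1,7]-hydrogen shift of Z-trienes is shut off.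

Step 13
Reactants: 20 the ring A diene acid
Product: 22 primary alcohol (C2 = CH2OH; C17 epimers), via mixed anhydride 21 (not isolated)
Conditions: i-BuOCOCl, N-methylmorpholine, THF, −15 °C; then NaBH4, H2O, 0 °C
Reagents that add atoms: none
Why: Mixed-anhydride activation and borohydride reduction convert the hindered acid chemoselectively into the alcohol without touching the tert-butyl ester or the diene.

Step 14
Reactants: 22 the primary alcohol
Product: 23 aldehyde (C2 = CHO; C17 epimers)
Conditions: Dess–Martin periodinane, NaHCO3, CH2Cl2, rt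
Reagents that add atoms: none
Why: Dess–Martin oxidation gives the non-enolisable neopentyl aldehyde on the quaternary C1.

Step 15
Reactants: 23 the C2 aldehyde; 24 vinylmagnesium bromide
Product: 25 (2S)-vinyl carbinol (C2–OH; C3=CH2; C17 epimers)
Conditions: THF, −78 °C (2.5 equiv of 24); aqueous NH4Cl
Reagents that add atoms: none
Why: Grignard 1,2-addition under Felkin–Anh control, with C10 as the large group anti to the nucleophile and attack past Me-15, should give the 2S alcohol; the excess reagent covers the free tertiary hydroxyl.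

Step 16
Reactants: 25 the vinyl carbinol
Product: 26 C11,C12-diol (ring A ene-diol; C17 epimers)
Conditions: OsO4 (2 mol%), N-methylmorpholine N-oxide, acetone/H2O, 0 °C
Reagents that add atoms: N-methylmorpholine N-oxide C[N+]1([O-])CCOCC1; water O
Why: Upjohn dihydroxylation of the most electron-rich alkene, the trisubstituted C11=C12 of the diene, from the face opposite the C9 substituent and Me-15 sets C11 and C12 with both hydroxyls cis to H-10.

Step 17
Reactants: 26 the triol
Product: 27 C2,C12-diacetate (C17 epimers)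
Conditions: Ac2O, pyridine, 4-(dimethylamino)pyridine (cat.), CH2Cl2, 0 °C to rt
Reagents that add atoms: acetic anhydride CC(=O)OC(C)=O
Why: Acetylation of the two secondary hydroxyls; the tertiary hydroxyls on C8 and C11 are not acylated under these conditions.

Step 18
Reactants: 27 the diacetate
Product: 28 lactol acid (C6 hemiacetal; O7–H and C19 acid free; C17 epimers)
Conditions: CF3CO2H/H2O (4:1), 0 °C
Reagents that add atoms: none
Why: Acidolysis removes the isopropylidene acetal and the tert-butyl ester in one operation before any acid-labile epoxide exists; the acetates and the inductively deactivated allylic and tertiary C–O bonds should survive.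

Step 19
Reactants: 28 the lactol acid
Product: 29 13,14-epoxide of 28 (epoxide cis to O11 and O12; C17 epimers)
Conditions: VO(acac)2 (5 mol%), t-BuOOH, CH2Cl2, 0 °C to rt
Reagents that add atoms: tert-butyl hydroperoxide CC(C)(C)OO
Why: Vanadium-catalysed hydroxyl-directed epoxidation, in which the tertiary C11 hydroxyl (homoallylic to C13=C14 in a cyclohex-3-enol array) delivers oxygen to its own face; the vinyl group has no free allylic hydroxyl and is left.

Step 20
Reactants: 29 the epoxy lactol acid; 30 1,4-dibromobut-2-yne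
Product: 33 γ-lactone diol (C6–OH syn to O7; 2-substituted butadiene on C6; C17 epimers), via propargylic indium reagent 31 (not isolated), via seco acid 32 (not isolated)
Conditions: In powder, THF/H2O, rt; then aqueous HCl to pH 3, rt
Reagents that add atoms: none
Why: Barbier-type indium-mediated 1,3-butadien-2-ylation of the lactol in water, with chelation by the free α-hydroxyl (O7) giving the syn C6 carbinol; on acidification the γ-hydroxy acid lactonises through O7, the lactone that places C6 and C9 trans.

Step 21
Reactants: 33 the γ-lactone diol (C17 epimers)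
Product: 34 γ-lactone diol with Me-18 cis to O8 (17R as in the target)
Conditions: 1,8-diazabicyclo[5.4.0]undec-7-ene (0.5 equiv), CH2Cl2, rt
Reagents that add atoms: none
Why: Base-mediated epimerisation through the lactone enolate funnels both epimers to the more stable one, with Me-18 trans to the bulky C9 substituent and cis to O8.

Step 22
Reactants: 34 the equilibrated lactone diol
Product: 35 (6S)-allylic chloride
Conditions: PPh3, Cl3CC(O)CCl3, CH2Cl2, −20 to 0 °C
Reagents that add atoms: hexachloroacetone ClC(Cl)(Cl)C(=O)C(Cl)(Cl)Cl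
Why: Appel-type chlorination of the allylic C6 alcohol by SN2 on the alkoxyphosphonium ion, with inversion and without allylic shift, sets C6; the hydroxyl on C9 and the tertiary hydroxyls are too hindered.

Step 23
Reactants: 35 the allylic chloride
Product: 36 9-O-deacetyl target (ten-membered ring closed; 3Z)
Conditions: second-generation Hoveyda–Grubbs catalyst (H2IMes)Cl2Ru=CH(2-i-PrOC6H4) (10 mol%), toluene (0.5 mM), 80 °C
Reagents that add atoms: none
Why: Ring-closing metathesis between the C3 vinyl group and the monosubstituted alkene of the 2-substituted butadiene closes the ten-membered ring and keeps the C5=C16 methylene; in a cyclodecene the cis alkene is the less strained isomer.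

Step 24
Reactants: 36 the 9-O-deacetyl target
Product: 37 CNP0331168.1
Conditions: Ac2O, Et3N, 4-(dimethylamino)pyridine, CH2Cl2, rt
Reagents that add atoms: acetic anhydride CC(=O)OC(C)=O
Why: Nucleophile-catalysed acylation of the remaining secondary hydroxyl on C9; the tertiary hydroxyls on C8 and C11 stay free.

**Compound list**

1 | L-arabinose | O=C[C@H](O)[C@@H](O)[C@@H](O)CO | starting material
2 | 5-O-(tert-butyldiphenylsilyl)-L-arabinofuranose (both anomers) | CC(C)(C)[Si](c1ccccc1)(c1ccccc1)OC[C@@H]1OC(O)[C@H](O)[C@H]1O | intermediate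
3 | 5-O-(tert-butyldiphenylsilyl)-1,2-O-isopropylidene-β-L-arabinofuranose | CC(C)(C)[Si](c1ccccc1)(c1ccccc1)OC[C@@H]1O[C@@H]2OC(C)(C)O[C@@H]2[C@H]1O | intermediate
4 | 5-O-(tert-butyldiphenylsilyl)-1,2-O-isopropylidene-β-L-threo-pentofuranos-3-ulose | CC(C)(C)[Si](c1ccccc1)(c1ccccc1)OC[C@@H]1O[C@@H]2OC(C)(C)O[C@@H]2C1=O | intermediate
5 | tert-butyl propanoate | CCC(=O)OC(C)(C)C | starting material
6 | lithium enolate of tert-butyl propanoate | CC=C(O[Li])OC(C)(C)C | intermediate
7 | 3-C-[1-(tert-butoxycarbonyl)ethyl]-5-O-(tert-butyldiphenylsilyl)-1,2-O-isopropylidene-β-L-lyxofuranose (tertiary OH cis to the dioxolane; C17 epimers) | CC(C)(C)[Si](c1ccccc1)(c1ccccc1)OC[C@@H]1O[C@@H]2OC(C)(C)O[C@@H]2[C@@]1(O)C(C)C(=O)OC(C)(C)C | intermediate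
8 | 3-C-[1-(tert-butoxycarbonyl)ethyl]-1,2-O-isopropylidene-β-L-lyxofuranose (C17 epimers) | OC[C@@H]1O[C@@H]2OC(C)(C)O[C@@H]2[C@@]1(O)C(C)C(=O)OC(C)(C)C | intermediate
9 | 3-C-[1-(tert-butoxycarbonyl)ethyl]-1,2-O-isopropylidene-β-L-lyxo-pentodialdo-1,4-furanose (C10 aldehyde; C17 epimers) | O=C[C@@H]1O[C@@H]2OC(C)(C)O[C@@H]2[C@@]1(O)C(C)C(=O)OC(C)(C)C | intermediate
10 | 2-(triphenylphosphoranylidene)propanal | CC(C=O)=P(c1ccccc1)(c1ccccc1)c1ccccc1 | starting material
11 | (E)-enal: furanose C9 carries CH=C(CH3)CHO (C17 epimers) | O=C/C(C)=C/[C@@H]1O[C@@H]2OC(C)(C)O[C@@H]2[C@@]1(O)C(C)C(=O)OC(C)(C)C | intermediate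
12 | (E)-allylic alcohol from 11 (C17 epimers) | OC/C(C)=C/[C@@H]1O[C@@H]2OC(C)(C)O[C@@H]2[C@@]1(O)C(C)C(=O)OC(C)(C)C | intermediate
13 | (E)-allylic bromide (C17 epimers) | BrC/C(C)=C/[C@@H]1O[C@@H]2OC(C)(C)O[C@@H]2[C@@]1(O)C(C)C(=O)OC(C)(C)C | intermediate
14 | (E)-allylic triphenylphosphonium bromide (C17 epimers) | [Br-].c1ccccc1[P+](c1ccccc1)(c1ccccc1)C/C(C)=C/[C@@H]1O[C@@H]2OC(C)(C)O[C@@H]2[C@@]1(O)C(C)C(=O)OC(C)(C)C | intermediate
15 | 3-methylfuran-2-carboxylic acid | Cc1ccoc1C(=O)O | starting material
16 | 5-hydroxy-3-methylfuran-2(5H)-one (racemic lactol) | CC1=CC(O)OC1=O | intermediate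
17 | potassium (Z)-2-methyl-4-oxobut-2-enoate | O=C/C=C(C)\C(=O)[O-].[K+] | intermediate
18 | allylic phosphonium ylide from 14 (C17 epimers) | c1ccccc1P(c1ccccc1)(c1ccccc1)=C/C(C)=C/[C@@H]1O[C@@H]2OC(C)(C)O[C@@H]2[C@@]1(O)C(C)C(=O)OC(C)(C)C | intermediate
19 | (2Z,4Z,6E)-2,6-dimethylhepta-2,4,6-trienoic acid with the branched furanose on its C7 (C17 epimers) | OC(=O)/C(C)=C\C=C/C(C)=C/[C@@H]1O[C@@H]2OC(C)(C)O[C@@H]2[C@@]1(O)C(C)C(=O)OC(C)(C)C | intermediate
20 | ring A diene acid: C1(Me)(CO2H), C13=C14, C11(Me)=C12, C10–H cis to the carboxyl, C10 bonded to furanose C9 (C17 epimers) | OC(=O)[C@@]1(C)C=CC=C(C)[C@@H]1[C@@H]2O[C@@H]3OC(C)(C)O[C@@H]3[C@@]2(O)C(C)C(=O)OC(C)(C)C | intermediate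
21 | isobutyl carbonic mixed anhydride of 20 | CC(C)COC(=O)OC(=O)[C@@]1(C)C=CC=C(C)[C@@H]1[C@@H]2O[C@@H]3OC(C)(C)O[C@@H]3[C@@]2(O)C(C)C(=O)OC(C)(C)C | intermediate
22 | ring A diene primary alcohol (C2 = CH2OH; C17 epimers) | OC[C@@]1(C)C=CC=C(C)[C@@H]1[C@@H]2O[C@@H]3OC(C)(C)O[C@@H]3[C@@]2(O)C(C)C(=O)OC(C)(C)C | intermediate
23 | ring A diene aldehyde (C2 = CHO; C17 epimers) | O=C[C@@]1(C)C=CC=C(C)[C@@H]1[C@@H]2O[C@@H]3OC(C)(C)O[C@@H]3[C@@]2(O)C(C)C(=O)OC(C)(C)C | intermediate
24 | vinylmagnesium bromide | C=C[Mg]Br | starting material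
25 | (2S)-vinyl carbinol on the ring A diene (C17 epimers) | C=C[C@H](O)[C@@]1(C)C=CC=C(C)[C@@H]1[C@@H]2O[C@@H]3OC(C)(C)O[C@@H]3[C@@]2(O)C(C)C(=O)OC(C)(C)C | intermediate
26 | C11,C12-diol: ring A with C13=C14, hydroxyls on C11 and C12 cis to H-10 (C17 epimers) | C=C[C@H](O)[C@@]1(C)C=C[C@@H](O)[C@@](C)(O)[C@@H]1[C@@H]2O[C@@H]3OC(C)(C)O[C@@H]3[C@@]2(O)C(C)C(=O)OC(C)(C)C | intermediate
27 | C2,C12-diacetate of 26 (C17 epimers) | C=C[C@H](OC(C)=O)[C@@]1(C)C=C[C@@H](OC(C)=O)[C@@](C)(O)[C@@H]1[C@@H]2O[C@@H]3OC(C)(C)O[C@@H]3[C@@]2(O)C(C)C(=O)OC(C)(C)C | intermediate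
28 | lactol acid: acetonide and tert-butyl ester removed (anomers; C17 epimers) | C=C[C@H](OC(C)=O)[C@@]1(C)C=C[C@@H](OC(C)=O)[C@@](C)(O)[C@@H]1[C@@H]2OC(O)[C@H](O)[C@@]2(O)C(C)C(=O)O | intermediate
29 | 13,14-epoxide of 28, oxygen cis to O11 and O12 (anomers; C17 epimers) | C=C[C@H](OC(C)=O)[C@@]1(C)[C@H]4O[C@H]4[C@@H](OC(C)=O)[C@@](C)(O)[C@@H]1[C@@H]2OC(O)[C@H](O)[C@@]2(O)C(C)C(=O)O | intermediate
30 | 1,4-dibromobut-2-yne | BrCC#CCBr | starting material
31 | 4-bromobut-2-ynylindium dibromide | BrCC#CC[In](Br)Br | intermediate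
32 | seco acid: open chain with hydroxyls on C6, C7, C8 and C9, C19 acid, butadien-2-yl on C6 (C17 epimers) | C=C[C@H](OC(C)=O)[C@@]1(C)[C@H]4O[C@H]4[C@@H](OC(C)=O)[C@@](C)(O)[C@@H]1[C@H](O)[C@](O)(C(C)C(=O)O)[C@@H](O)[C@H](O)C(=C)C=C | intermediate
33 | γ-lactone diol (O7–C19 lactone; C6–OH; C9–OH; C17 epimers) | C=C[C@H](OC(C)=O)[C@@]1(C)[C@H]4O[C@H]4[C@@H](OC(C)=O)[C@@](C)(O)[C@@H]1[C@H](O)[C@]2(O)C(C)C(=O)O[C@H]2[C@H](O)C(=C)C=C | intermediate
34 | γ-lactone diol with Me-18 cis to O8 (17R) | C=C[C@H](OC(C)=O)[C@@]1(C)[C@H]4O[C@H]4[C@@H](OC(C)=O)[C@@](C)(O)[C@@H]1[C@H](O)[C@]2(O)[C@@H](C)C(=O)O[C@H]2[C@H](O)C(=C)C=C | intermediate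
35 | (6S)-allylic chloride, acyclic metathesis precursor | C=C[C@H](OC(C)=O)[C@@]1(C)[C@H]4O[C@H]4[C@@H](OC(C)=O)[C@@](C)(O)[C@@H]1[C@H](O)[C@]2(O)[C@@H](C)C(=O)O[C@H]2[C@@H](Cl)C(=C)C=C | intermediate
36 | 9-O-deacetyl target (ten-membered ring; 3Z; C9–OH) | C=C1/C=C\[C@H](OC(C)=O)[C@@]2(C)[C@H]3O[C@H]3[C@@H](OC(C)=O)[C@@](C)(O)[C@@H]2[C@H](O)[C@]2(O)[C@@H](C)C(=O)O[C@H]2[C@H]1Cl | intermediate
37 | CNP0331168.1 | C=C1/C=C\[C@H](OC(C)=O)[C@@]2(C)[C@H]3O[C@H]3[C@@H](OC(C)=O)[C@@](C)(O)[C@@H]2[C@H](OC(C)=O)[C@]2(O)[C@@H](C)C(=O)O[C@H]2[C@H]1Cl | target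

**Count and risks**

Total steps: 24. Longest linear sequence: 23 steps (steps 1–10 and 12–24, from L-arabinose).

Steps most likely to fail:

1. Step 12. The olefination may give too little of the 12Z triene (the 12E isomer cannot close), the formyl carboxylate may be lost to base, and the facial relay from C9 may erode at the closure temperature. The fallback builds the Z triene by alkyne semireduction; it does not improve the facial relay, because it uses the same electrocyclisation. It sets out from enal 11 and comes back at alcohol 22. Enal 11 is homologated with dimethyl (1-diazo-2-oxopropyl)phosphonate (K2CO3, MeOH) to the terminal enyne F1. Sonogashira coupling (Pd(PPh3)4, CuI, Et3N) with methyl (Z)-3-iodo-2-methylacrylate, a known building block, gives the dienyne ester F2. Semihydrogenation over Pd/CaCO3 poisoned with Pb(OAc)2 and quinoline fixes the central Z alkene in the triene ester F3. This is closed thermally under neutral conditions (toluene, 90 °C) to the ring A diene methyl ester F4, and i-Bu2AlH (toluene, −78 °C) reduces the methyl ester to alcohol 22.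

2. Step 23. Oligomerisation may outrun closure of the ten-membered ring, the catalyst may engage the 1,1-disubstituted alkene of the diene or be lost to the allylic chloride, and E/Z mixtures may form. The fallback reverses ring closure and halogenation; it sets out from 34 and comes back at 36. The same ruthenium catalyst is applied to the allylic alcohol 34 to give the macrocyclic diol F6, and the C6 hydroxyl of the closed ring is then replaced by chloride with inversion (PPh3, hexachloroacetone), which gives 36.

3. Step 15. The three substituents on C1 differ little in size, so facial selectivity in the vinyl addition may be poor. The fallback replaces substrate control by reagent control; it sets out from 25 (as its C2 epimer mixture) and comes back at 25. The mixture is oxidised with Dess–Martin periodinane to the vinyl ketone F5, which is reduced with (R)-2-methyl-CBS-oxazaborolidine and catecholborane (toluene, −78 °C), with the quaternary C1 as the large group, to the 2S alcohol 25.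

Further compounds
F1 | step 12 | terminal enyne from 11 (C12≡C13–H; C17 epimers) | C#C/C(C)=C/[C@@H]1O[C@@H]2OC(C)(C)O[C@@H]2[C@@]1(O)C(C)C(=O)OC(C)(C)C
F2 | step 12 | methyl (2Z,6E)-2,6-dimethylhepta-2,6-dien-4-ynoate with the branched furanose on its C7 (C17 epimers) | COC(=O)/C(C)=C\C#C/C(C)=C/[C@@H]1O[C@@H]2OC(C)(C)O[C@@H]2[C@@]1(O)C(C)C(=O)OC(C)(C)C
F3 | step 12 | methyl (2Z,4Z,6E)-triene ester, methyl ester of 19 (C17 epimers) | COC(=O)/C(C)=C\C=C/C(C)=C/[C@@H]1O[C@@H]2OC(C)(C)O[C@@H]2[C@@]1(O)C(C)C(=O)OC(C)(C)C
F4 | step 12 | ring A diene methyl ester, methyl ester of 20 (C17 epimers) | COC(=O)[C@@]1(C)C=CC=C(C)[C@@H]1[C@@H]2O[C@@H]3OC(C)(C)O[C@@H]3[C@@]2(O)C(C)C(=O)OC(C)(C)C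
F5 | step 15 | vinyl ketone at C2 on the ring A diene (C17 epimers) | C=CC(=O)[C@@]1(C)C=CC=C(C)[C@@H]1[C@@H]2O[C@@H]3OC(C)(C)O[C@@H]3[C@@]2(O)C(C)C(=O)OC(C)(C)C
F6 | step 23 | macrocyclic diol: ten-membered ring closed, C6–OH (precursor configuration) and C9–OH free | C=C1/C=C\[C@H](OC(C)=O)[C@@]2(C)[C@H]3O[C@H]3[C@@H](OC(C)=O)[C@@](C)(O)[C@@H]2[C@H](O)[C@]2(O)[C@@H](C)C(=O)O[C@H]2[C@@H]1O
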